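The 5–7 core is traced back to a cis-decalin by cutting the ring-fusion bond C1–C5. C1 is the methyl-bearing quaternary carbon. C5 is the methine between the C4 isopropyl carbinol and the C6 ester carbon, and the bond is shared by the cyclopentane and the cycloheptane. In mesylate 11 a semipinacol 1,2-shift moves C1 from C6 to C5. That one operation contracts one cyclohexane to the cyclopentane, expands the other to the cycloheptanone, inverts C5 to give the trans fusion, keeps C1 and C4, and unveils the C6 ketone. It exploits the aldol pattern C4(OH)–C5–C6(=O) next to C1. The precursor is an all-cis 4,5,6-triol 5-mesylate, built from one stereocentre (C1) set by a chiral-imine Michael addition.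

Key step: step 6

Remark: the daucane numbers of the target are carried through all intermediates. C1 is the quaternary CH3-bearing carbon, C4 the isopropyl carbinol, C5 the ring-fusion CH, C6 the ester carbon, C8 the methylene-bearing carbon and C9 the allylic carbinol. β is the face of the C1 methyl group.

Step 1
Reactants: 1 7-methyl-1,4-dioxaspiro[4.5]decan-8-one (racemic); 2 (R)-1-phenylethylamine; 3 methyl vinyl ketone
Product: 6 (R)-7-methyl-7-(3-oxobutyl)-1,4-dioxaspiro[4.5]decan-8-one, via ketimine 4 (not isolated), via adduct ketimine 5 (not isolated)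
Conditions: 2, toluene, reflux (Dean–Stark); 3, THF, rt; 20% aq AcOH, rt
Reagents that add atoms: water, O
Why: Chiral-imine (secondary-enamine) deracemising Michael addition, in which the more substituted enamine tautomer of 4 adds to the enone through a compact aza-ene-like transition state on the face left open by the phenylethyl group, so quaternary C1 should be set as R whatever the configuration of 1, and hydrolysis returns the auxiliary.

Step 2
Reactants: 6 (R)-7-methyl-7-(3-oxobutyl)-1,4-dioxaspiro[4.5]decan-8-one
Product: 7 (R)-6,6-ethylenedioxy-4a-methyl-4,4a,5,6,7,8-hexahydronaphthalen-2(3H)-one (C4 ketone, C5=C6, C9 ketal)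
Conditions: NaOMe (cat.), MeOH, 60 °C
Reagents that add atoms: none
Why: Intramolecular aldol condensation (second half of a Robinson annulation), in which the methyl ketone enolate carbon C5 attacks the ring ketone C6 and dehydration gives the conjugated octalone without touching C1 or the base-stable ketal.

Step 3
Reactants: 7 octalone
Product: 8 (1R,4R)-allylic alcohol (4β-hydroxy-4α-isopropyl-1β-methyl-Δ5(6)-octalin, C9 ethylene ketal)
Conditions: i-PrMgCl, CeCl3, THF, −78 to 0 °C
Reagents that add atoms: isopropylmagnesium chloride, CC(C)[Mg]Cl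
Why: Organocerium 1,2-addition to an enone, where the weakly basic reagent suppresses enolisation, reduction and 1,4-addition and attacks C4 along the pseudoaxial α trajectory of the cyclohexenone, anti to the angular methyl, placing isopropyl α and hydroxyl β.

Step 4
Reactants: 8 allylic alcohol
Product: 10 (1R,4R,5S,6R)-cis-decalin-4β,5β,6β-triol (4α-isopropyl, 1β-methyl, C9 ethylene ketal), via osmate(VI) ester 9 (not isolated)
Conditions: OsO4 (1.05 equiv), TMEDA, CH2Cl2, −78 °C; aq Na2SO3, THF, reflux
Reagents that add atoms: osmium tetroxide, O=[Os](=O)(=O)=O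
Why: Hydrogen-bond-directed syn-dihydroxylation, in which the OsO4·TMEDA complex is anchored by the C4β hydroxyl (the α face of C5 is also screened by the isopropyl group) and adds to the β face of C5=C6, which sets C5 and C6 and turns the octalin into the cis-decalin.

Step 5
Reactants: 10 triol
Product: 11 5β-mesylate of triol 10 (4β,6β-diol)
Conditions: MsCl, Et3N, CH2Cl2, −20 to 0 °C
Reagents that add atoms: methanesulfonyl chloride, CS(=O)(=O)Cl
Why: Chemoselective sulfonylation through sulfene, where only the secondary equatorial C5 hydroxyl reacts and the two tertiary axial hydroxyls stay free, with no change at any stereocentre.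

Step 6
Reactants: 11 mesylate
Product: 12 (1R,4R,5R)-4β-hydroxy-4α-isopropyl-1β-methyl-trans-perhydroazulen-6-one C9 ethylene ketal (5αH)
Conditions: Et3Al (4 equiv), CH2Cl2, −78 to −20 °C; aq Rochelle salt
Reagents that add atoms: none
Why: Triethylaluminium converts the hydroxyls into aluminium alkoxides and activates the sulfonate, and the push from the C6 oxygen drives a concerted suprafacial 1,2-shift of C1 from C6 to C5 with loss of mesylate, the closest known type being the pinacol-type (semipinacol) rearrangement of 1,2-diol monosulfonates that turns 9-hydroxy-1-decalyl sulfonates into hydroazulenones. Both rings are closed by this one migration and not by an exo or endo attack: the cyclohexane C1–C6 loses C6 and becomes the cyclopentane C1–C2–C3–C4–C5, while C5 is inserted into the other ring to give the cycloheptanone C1–C5–C6–C7–C8–C9–C10. C5 is the only new stereocentre and is set by inversion (C1 enters anti to the β-equatorial mesylate, so H5 ends α, trans to the C1 methyl), C1 migrates with retention and C4 is untouched. The alignment comes from the substrate: in the chair–chair conformer that keeps isopropyl equatorial the C5–OMs bond is equatorial and antiperiplanar to C1–C6, C7 is gauche, and both neighbouring oxygens are cis to the mesylate so that no epoxide can form. The selectivity needed is C1 over C3 (the C3–C4 bond is also antiperiplanar and C4 carries a hydroxyl), and it rests on the much higher migratory aptitude of the fully substituted C1 under Lewis-acidic, charge-developing conditions and on relief of the congested C1–C6 bond. The low temperature and the aluminium aldolate should protect the β-hydroxy ketone from retro-aldol cleavage and dehydration.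

Step 7
Reactants: 12 β-hydroxy ketone
Product: 13 (1R,4R,5S,6S)-4β,6α-diol (C9 ethylene ketal)
Conditions: Me4NBH(OAc)3, MeCN/AcOH, −30 °C
Reagents that add atoms: none
Why: Hydroxyl-directed Evans–Saksena reduction, in which the acetoxyborohydride bound to the C4β oxygen delivers hydride intramolecularly to the β face of the C6 ketone, so the new hydroxyl should end α (6S).

Step 8
Reactants: 14 vanillic acid
Product: 16 4-(tert-butyldimethylsilyloxy)-3-methoxybenzoic acid, via bis-silyl derivative 15 (not isolated)
Conditions: TBSCl (2.3 equiv), imidazole, DMF, rt; K2CO3 (cat.), MeOH/H2O, rt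
Reagents that add atoms: tert-butyldimethylsilyl chloride, CC(C)(C)[Si](C)(C)Cl
Why: Silyl protection followed by selective solvolysis, because the silyl ester is far more labile than the aryl silyl ether and is hydrolysed alone.

Step 9
Reactants: 13 diol; 16 protected vanillic acid
Product: 17 6α-[4-(TBSO)-3-methoxybenzoate] of diol 13
Conditions: DCC, DMAP, CH2Cl2, reflux
Reagents that add atoms: none
Why: Steglich esterification, where only the secondary C6 hydroxyl is acylated because the tertiary C4 hydroxyl is inert under these conditions, and C6 keeps its configuration since the C–O bond is not broken.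

Step 10
Reactants: 17 ester ketal
Product: 18 C9 ketone
Conditions: AcOH/H2O/THF (3:1:1), 45 °C
Reagents that add atoms: water, O
Why: Mild acid-catalysed ketal hydrolysis, which should leave the aryl silyl ether, the aroyl ester and the non-allylic tertiary alcohol untouched.

Step 11
Reactants: 18 ketone
Product: 19 8-methylene-9-ketone (α-methylene cycloheptanone)
Conditions: (CH2O)n, i-Pr2NH·TFA, TFA (10 mol %), THF, reflux
Reagents that add atoms: paraformaldehyde (as formaldehyde), C=O
Why: Mannich-type α-methylenation (aminomethylation then elimination), where C8 reacts because the other α-position C10 is neopentyl, next to quaternary C1, and the near-neutral medium spares ester, silyl ether and alcohol.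

Step 12
Reactants: 19 enone
Product: 20 (9S)-allylic alcohol (9α-OH, O-TBS-protected target)
Conditions: (R)-Me-CBS (0.5 equiv), catecholborane, toluene, −78 °C
Reagents that add atoms: none
Why: Corey–Bakshi–Shibata reduction, where with the branched sp2 carbon C8 as the large group and the C10 methylene as the small one the (R)-oxazaborolidine should deliver hydride to the β face and give the 9α (S) carbinol by pure 1,2-reduction.

Step 13
Reactants: 20 silyl ether
Product: 21 target CNP0330487.1
Conditions: TBAF, AcOH, THF, 0 °C
Reagents that add atoms: none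
Why: Buffered fluoride desilylation of the aryl silyl ether, which is fast and leaves the ester, the allylic alcohol and all five stereocentres unchanged.

Compound list
1 | 7-methyl-1,4-dioxaspiro[4.5]decan-8-one (racemic) | CC1CC2(CCC1=O)OCCO2 | starting material
2 | (R)-1-phenylethylamine | C[C@@H](N)c1ccccc1 | starting material
3 | methyl vinyl ketone | C=CC(C)=O | starting material
4 | ketimine of 1 and 2 | CC1CC2(CCC1=N[C@H](C)c1ccccc1)OCCO2 | intermediate
5 | Michael adduct ketimine (C1 R) | C[C@@]1(CCC(C)=O)CC2(CCC1=N[C@H](C)c1ccccc1)OCCO2 | intermediate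
6 | (R)-7-methyl-7-(3-oxobutyl)-1,4-dioxaspiro[4.5]decan-8-one | C[C@@]1(CCC(C)=O)CC2(CCC1=O)OCCO2 | intermediate
7 | (R)-6,6-ethylenedioxy-4a-methyl-4,4a,5,6,7,8-hexahydronaphthalen-2(3H)-one | C[C@]12CCC(=O)C=C1CCC1(C2)OCCO1 | intermediate
8 | (1R,4R)-4β-hydroxy-4α-isopropyl-1β-methyl-Δ5(6)-octalin C9 ketal | C[C@]12CC[C@@](O)(C(C)C)C=C1CCC1(C2)OCCO1 | intermediate
9 | 5β,6β-osmate(VI) ester of 8, TMEDA complex | C[C@]12CC[C@@](O)(C(C)C)[C@@H]3O[Os](=O)(=O)O[C@]13CCC4(C2)OCCO4.CN(C)CCN(C)C | intermediate
10 | (1R,4R,5S,6R)-cis-decalin-4β,5β,6β-triol, 4α-isopropyl, 1β-methyl, C9 ketal | C[C@]12CC[C@@](O)(C(C)C)[C@H](O)[C@@]1(O)CCC3(C2)OCCO3 | intermediate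
11 | 5β-mesylate of 10 | C[C@]12CC[C@@](O)(C(C)C)[C@H](OS(C)(=O)=O)[C@@]1(O)CCC3(C2)OCCO3 | intermediate
12 | (1R,4R,5R)-4β-hydroxy-4α-isopropyl-1β-methyl-5αH-perhydroazulen-6-one C9 ketal | O=C1CCC2(OCCO2)C[C@@]2(C)CC[C@@](O)(C(C)C)[C@H]12 | intermediate
13 | (1R,4R,5S,6S)-4β,6α-diol C9 ketal | O[C@H]1CCC2(OCCO2)C[C@@]2(C)CC[C@@](O)(C(C)C)[C@H]12 | intermediate
14 | vanillic acid | COc1cc(C(=O)O)ccc1O | starting material
15 | tert-butyldimethylsilyl 4-(tert-butyldimethylsilyloxy)-3-methoxybenzoate | COc1cc(C(=O)O[Si](C)(C)C(C)(C)C)ccc1O[Si](C)(C)C(C)(C)C | intermediate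
16 | 4-(tert-butyldimethylsilyloxy)-3-methoxybenzoic acid | COc1cc(C(=O)O)ccc1O[Si](C)(C)C(C)(C)C | intermediate
17 | 6α-aroyl ester of 13 (C9 ketal, aryl OTBS) | COc1cc(C(=O)O[C@H]2CCC3(OCCO3)C[C@@]3(C)CC[C@@](O)(C(C)C)[C@H]23)ccc1O[Si](C)(C)C(C)(C)C | intermediate
18 | C9 ketone | COc1cc(C(=O)O[C@H]2CCC(=O)C[C@@]3(C)CC[C@@](O)(C(C)C)[C@H]23)ccc1O[Si](C)(C)C(C)(C)C | intermediate
19 | 8-methylene-9-ketone | COc1cc(C(=O)O[C@H]2CC(=C)C(=O)C[C@@]3(C)CC[C@@](O)(C(C)C)[C@H]23)ccc1O[Si](C)(C)C(C)(C)C | intermediate
20 | 9α-alcohol, O-TBS-protected target | COc1cc(C(=O)O[C@H]2CC(=C)[C@@H](O)C[C@@]3(C)CC[C@@](O)(C(C)C)[C@H]23)ccc1O[Si](C)(C)C(C)(C)C | intermediate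
21 | CNP0330487.1, (1R,4R,5S,6S,9S)-4β,9α-dihydroxydauc-8(14)-en-6α-yl vanillate | C=C1C[C@H](OC(=O)c2ccc(O)c(OC)c2)[C@@H]2[C@](C)(CC[C@@]2(O)C(C)C)C[C@@H]1O | target

Total step count: 13. Longest linear sequence: 12 (steps 1–7 and 9–13).

Steps most likely to fail

Step 6. The C4 alkoxide may compete as the pushing group, so that C3 migrates instead of C1 and an acyl-hydrindane skeleton forms. The aldol product may also be lost by retro-aldol cleavage.
- The fallback removes the competing push instead of changing the promoter. It sets out from 9, which is isolated this time.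
- The only free hydroxyl of 9 (C4) is silylated with TESOTf and 2,6-lutidine to give the silylated osmate ester F1.
- Sulfite cleavage gives the 5β,6β-diol 4-triethylsilyl ether F2, and mesylation gives the 5β-mesylate F3, in which only the C6 hydroxyl can drive a shift.
- KOt-Bu in THF/t-BuOH then gives the rearranged silyloxy ketone F4, and HF·pyridine returns to the route at 12.

Step 4. Facial selectivity may be poor (attack anti to the angular methyl, leading to the trans-decalin series), or addition to the hindered trisubstituted alkene may be sluggish.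
- The fallback sets out from 8 and delivers both oxygens by epoxidation and double inversion instead of osmylation.
- Hydroxyl-directed epoxidation (VO(acac)2, t-BuOOH) gives the 5β,6β-epoxy alcohol F5.
- Halide-catalysed CO2 insertion (Bu4NBr, Lewis-acid catalyst, CO2 pressure) opens C5 from the α face and recloses from the β face, giving the cis-5β,6β-cyclic carbonate F6.
- Aqueous NaOH returns to the route at 10.

Step 12. The substrate bias (hydride attack on the α face, away from the C1 methyl) may override the catalyst. Borane may also add to the exocyclic alkene.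
- The fallback sets out from 19, accepts the substrate preference and corrects it afterwards.
- Luche reduction gives the 9β-alcohol F7.
- Mitsunobu inversion with 4-nitrobenzoic acid gives the 9α-(4-nitrobenzoate) F8, watching for SN2′ attack at the methylene carbon.
- K2CO3 in MeOH cleaves the activated nitrobenzoate together with the aryl silyl ether while the hindered vanillate stays, so the route is rejoined at 21.

Further compounds
F1 | step 6 | 4-O-triethylsilyl osmate(VI) ester, TMEDA complex | C[C@]12CC[C@@](O[Si](CC)(CC)CC)(C(C)C)[C@@H]3O[Os](=O)(=O)O[C@]13CCC4(C2)OCCO4.CN(C)CCN(C)C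
F2 | step 6 | 5β,6β-diol 4-triethylsilyl ether | C[C@]12CC[C@@](O[Si](CC)(CC)CC)(C(C)C)[C@H](O)[C@@]1(O)CCC3(C2)OCCO3
F3 | step 6 | 5β-mesylate 4-triethylsilyl ether | C[C@]12CC[C@@](O[Si](CC)(CC)CC)(C(C)C)[C@H](OS(C)(=O)=O)[C@@]1(O)CCC3(C2)OCCO3
F4 | step 6 | 4-O-triethylsilyl ether of ketone 12 | O=C1CCC2(OCCO2)C[C@@]2(C)CC[C@@](O[Si](CC)(CC)CC)(C(C)C)[C@H]12
F5 | step 4 | 5β,6β-epoxy-4β-alcohol | C[C@]12CC[C@@](O)(C(C)C)[C@@H]3O[C@]13CCC4(C2)OCCO4
F6 | step 4 | 5β,6β-cyclic carbonate 4β-alcohol | C[C@]12CC[C@@](O)(C(C)C)[C@@H]3OC(=O)O[C@]13CCC4(C2)OCCO4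
F7 | step 12 | 9β-alcohol (C9 epimer of 20) | COc1cc(C(=O)O[C@H]2CC(=C)[C@H](O)C[C@@]3(C)CC[C@@](O)(C(C)C)[C@H]23)ccc1O[Si](C)(C)C(C)(C)C
F8 | step 12 | 9α-(4-nitrobenzoate) | COc1cc(C(=O)O[C@H]2CC(=C)[C@@H](OC(=O)c4ccc([N+](=O)[O-])cc4)C[C@@]3(C)CC[C@@](O)(C(C)C)[C@H]23)ccc1O[Si](C)(C)C(C)(C)C
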